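The route rests on the C10–C9 bond. C10 of ring A is fully substituted, sits beside C5 and two bonds from the gem-dimethyl carbon C4, and must take C9 on the face trans to C6. A UV-A [2+2] photocycloaddition of allene to a ring A enone (C2 carbonyl, C1=C10 alkene) makes this bond and a sacrificial C1–C11 bond in one operation, setting C10 from the C5 stereocentre of (R)-α-ionone. The precursor is the ionone-derived cyclohexenone whose C5 side chain carries the C8 ketone as a dioxolane. Ozonolysis and retro-Claisen opening then release a C9–C11 acetic acid arm for aldol closure of ring B; carboalumination and benzyl coupling finish the side chain.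

Key step: step 4

Remark: labdane numbering is used throughout; (R)-α-ionone is assumed purchasable in high enantiomeric purity, and its stereocentre maps directly onto C5 of the (5R,10R) target.

Step 1
Reactants: 1 (R)-α-ionone
Product: 2 (R)-dihydro-α-ionone [4-((1R)-2,6,6-trimethylcyclohex-2-en-1-yl)butan-2-one]
Conditions: Cu(OAc)2 (3 mol %), 1,2-bis(diphenylphosphino)benzene (3 mol %), (EtO)2MeSiH, t-BuOH, toluene, rt
Reagents that add atoms: none
Why: Copper hydride conjugate reduction (Stryker-type 1,4-reduction) delivers hydride only to the β-carbon of the acyclic enone, while the isolated ring alkene is inert and the neutral medium leaves the doubly allylic stereocentre untouched.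

Step 2
Reactants: 2 (R)-dihydro-α-ionone
Product: 3 2-methyl-2-{2-[(1R)-2,6,6-trimethylcyclohex-2-en-1-yl]ethyl}-1,3-dioxolane
Conditions: HOCH2CH2OH, PPTS (cat.), benzene, reflux (Dean–Stark)
Reagents that add atoms: ethylene glycol, OCCO
Why: Acid-catalysed ketalisation with azeotropic removal of water; the weak acid PPTS is chosen so that the ring alkene is not shifted to the tetrasubstituted position, which would erase the stereocentre.

Step 3
Reactants: 3 dioxolane of dihydro-α-ionone
Product: 4 (4R)-3,5,5-trimethyl-4-[2-(2-methyl-1,3-dioxolan-2-yl)ethyl]cyclohex-2-en-1-one (ring A enone)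
Conditions: Rh2(cap)4 (dirhodium tetrakis(caprolactamate), 1 mol %), t-BuOOH (in decane), K2CO3, CH2Cl2, rt
Reagents that add atoms: tert-butyl hydroperoxide, CC(C)(C)OO
Why: Radical allylic oxidation by tert-butylperoxyl radicals converts the only allylic ring methylene (C2) into the enone carbonyl; the tertiary allylic C5–H is shielded by the gem-dimethyl group and the chain and cannot give a ketone, and no base strong enough to deprotonate C5 of the product is present.

Step 4
Reactants: 4 ring A enone; 5 allene
Product: 6 (1S,5R,6S)-4,4,6-trimethyl-8-methylidene-5-[2-(2-methyl-1,3-dioxolan-2-yl)ethyl]bicyclo[4.2.0]octan-2-one (cis-fused methylenecyclobutane; C9 trans to C6)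
Conditions: allene (excess), hν (350–370 nm, Pyrex), THF, −78 °C
Reagents that add atoms: none
Why: This is the enone–allene [2+2] photocycloaddition, well established for β-substituted cyclohexenones: n→π* excitation and intersystem crossing give the twisted triplet enone, which is intercepted by allene to form a triplet 1,4-diradical that closes after spin inversion. The only ring formed, the cyclobutane C1–C10–C9–C11, is closed by radical recombination within that diradical, so that C10 is joined to a terminal allene carbon (future C9) and C1 to the central one (future C11), the head-to-head orientation that allene normally shows with cyclic enones. C10 is set by the resident C5 stereocentre: A(1,2) strain with the C10 methyl holds the C5 chain pseudo-axial, where it covers one face of C10, and the excited-state bond formation, far less sensitive to crowding at this fully substituted carbon than a thermal conjugate addition, should occur on the opposite face and place C9 trans to C6. C1 follows from the cis ring fusion imposed by the four-membered ring and is of no consequence, because C1 returns to CH2 in step 5. The step therefore needs this facial preference and the head-to-head regiochemistry; low temperature and a large excess of allene are used to suppress enone dimerisation.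

Step 5
Reactants: 6 photoadduct
Product: 8 2-{(1S,2R)-1,3,3-trimethyl-2-[2-(2-methyl-1,3-dioxolan-2-yl)ethyl]-5-oxocyclohexyl}acetic acid (keto acid), via cyclobutanone diketone 7 (not isolated)
Conditions: O3, CH2Cl2, −78 °C; Me2S; concentrate; then KOH, THF/H2O, 0 °C to rt; cold dilute HCl to pH 4–5
Reagents that add atoms: ozone, [O-][O+]=O; potassium hydroxide, [K+].[OH-]
Why: Ozonolysis of the only alkene gives a cyclobutanone β to the C2 ketone; hydroxide adds to the strained four-ring carbonyl and the C1–C11 bond breaks in a strain-driven retro-Claisen (β-diketone cleavage), returning C1 to CH2 and leaving the C9–C11 acetic acid arm on C10, while the dioxolane is inert to ozone and base.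

Step 6
Reactants: 8 keto acid
Product: 10 2-{(1S,2R)-1,3,3-trimethyl-2-[2-(2-methyl-1,3-dioxolan-2-yl)ethyl]cyclohexyl}acetic acid, via keto acid hydrazone 9 (not isolated)
Conditions: N2H4·H2O, KOH, diethylene glycol, 130 °C then 200 °C; cold dilute HCl to pH 4–5
Reagents that add atoms: none
Why: Wolff–Kishner reduction (Huang-Minlon procedure) turns the hindered C2 ketone into CH2 through its hydrazone with loss of N2; the carboxylate and the base-stable dioxolane are unaffected and no stereocentre lies α to the carbonyl.

Step 7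
Reactants: 10 deoxygenated acid
Product: 11 2-{(1S,2R)-1,3,3-trimethyl-2-[2-(2-methyl-1,3-dioxolan-2-yl)ethyl]cyclohexyl}ethan-1-ol
Conditions: LiAlH4, THF, 0 °C to reflux; aq. NaOH work-up
Reagents that add atoms: none
Why: LiAlH4 reduction of a carboxylic acid to the primary alcohol; the dioxolane is inert to hydride.

Step 8
Reactants: 11 primary alcohol
Product: 12 2-{(1S,2R)-1,3,3-trimethyl-2-[2-(2-methyl-1,3-dioxolan-2-yl)ethyl]cyclohexyl}acetaldehyde
Conditions: Pr4N[RuO4] (5 mol %), NMO, 4 Å MS, CH2Cl2, rt
Reagents that add atoms: none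
Why: Ley–Griffith oxidation stops at the aldehyde under neutral, anhydrous conditions that leave the ketal intact.

Step 9
Reactants: 12 ketal aldehyde
Product: 14 (4aR,8aR)-2,5,5,8a-tetramethyl-3,4,4a,5,6,7,8,8a-octahydronaphthalene-1-carbaldehyde (ent-drim-8-en-11-al), via keto aldehyde 13 (not isolated)
Conditions: PPTS, acetone/H2O, 50 °C; then piperidine, AcOH, benzene, 80 °C (Dean–Stark)
Reagents that add atoms: none
Why: Mild hydrolysis frees the C8 methyl ketone, and the secondary amine forms the enamine of the aldehyde much faster than that of the ketone, so that C9 adds to C8 (6-enolexo-exo-trig intramolecular aldol) and dehydration gives the conjugated tetrasubstituted C8=C9 enal as the thermodynamic product; no stereocentre is formed or disturbed.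

Step 10
Reactants: 14 enal
Product: 15 [(4aR,8aR)-2,5,5,8a-tetramethyl-3,4,4a,5,6,7,8,8a-octahydronaphthalen-1-yl]methanol (ent-drim-8-en-11-ol)
Conditions: NaBH4, MeOH, 0 °C
Reagents that add atoms: none
Why: Borohydride 1,2-reduction of the aldehyde; the fully substituted β-carbon C8 rules out conjugate reduction.

Step 11
Reactants: 15 allylic alcohol
Product: 16 (4aR,8aR)-1-(bromomethyl)-2,5,5,8a-tetramethyl-3,4,4a,5,6,7,8,8a-octahydronaphthalene
Conditions: PBr3, pyridine (cat.), Et2O, −10 °C to 0 °C; used at once
Reagents that add atoms: phosphorus tribromide, BrP(Br)Br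
Why: A primary allylic alcohol is converted into the bromide by SN2 displacement of its phosphite ester at low temperature; transposition to the fully substituted C8 is disfavoured.

Step 12
Reactants: 16 allylic bromide; 5 allene
Product: 17 (4aR,8aR)-1-(but-3-yn-1-yl)-2,5,5,8a-tetramethyl-3,4,4a,5,6,7,8,8a-octahydronaphthalene
Conditions: allene, n-BuLi (2 equiv), THF/Et2O, −78 to −15 °C; then 16, −78 °C to rt; H2O
Reagents that add atoms: none
Why: Propargylation of an allylic halide with 1,3-dilithiopropyne made in the flask from allene: its sp3 carbanion end displaces the primary allylic bromide (SN2, C11–C12 bond) and the acetylide end is protonated on work-up to the terminal alkyne, while an SN2' path would have to attack the fully substituted C8.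

Step 13
Reactants: 18 methyl 4-hydroxy-3-methylbenzoate
Product: 19 methyl 4-[(2,2-dimethylpropanoyl)oxy]-3-methylbenzoate
Conditions: t-BuCOCl, Et3N, DMAP (cat.), CH2Cl2, 0 °C to rt
Reagents that add atoms: pivaloyl chloride, CC(C)(C)C(=O)Cl
Why: DMAP-catalysed acylation of the phenol; the pivalate should withstand radical bromination and the organoaluminium step and is removed together with the methyl ester at the end.

Step 14
Reactants: 19 aryl pivalate
Product: 20 methyl 3-(bromomethyl)-4-[(2,2-dimethylpropanoyl)oxy]benzoate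
Conditions: NBS (1.05 equiv), AIBN (cat.), PhCF3, 85 °C
Reagents that add atoms: N-bromosuccinimide, O=C1CCC(=O)N1Br
Why: Wohl–Ziegler benzylic bromination of the only benzylic methyl; both ring substituents are acyl-type and deactivate the arene towards electrophilic bromination.

Step 15
Reactants: 17 terminal alkyne; 20 benzylic bromide
Product: 22 methyl 4-[(2,2-dimethylpropanoyl)oxy]-3-{(2E)-3-methyl-5-[(4aR,8aR)-2,5,5,8a-tetramethyl-3,4,4a,5,6,7,8,8a-octahydronaphthalen-1-yl]pent-2-en-1-yl}benzoate, via alkenyldimethylalane 21 (not isolated)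
Conditions: AlMe3 (2 equiv), Cp2ZrCl2 (0.2 equiv), CH2Cl2, 0 °C to rt; volatiles removed; then 20, Pd(PPh3)4 (5 mol %), THF, rt
Reagents that add atoms: trimethylaluminium, C[Al](C)C
Why: Negishi zirconium-catalysed carboalumination adds methyl and aluminium syn across the terminal alkyne with methyl on the internal carbon C13, which fixes the 13E geometry, and the alkenylalane then undergoes palladium-catalysed cross-coupling with the benzylic bromide with retention of alkene geometry; the tetrasubstituted C8=C9 alkene is inert to carbometalation.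

Step 16
Reactants: 22 protected coupling product
Product: 23 4-hydroxy-3-{(2E)-3-methyl-5-[(4aR,8aR)-2,5,5,8a-tetramethyl-3,4,4a,5,6,7,8,8a-octahydronaphthalen-1-yl]pent-2-en-1-yl}benzoic acid (target)
Conditions: KOH, THF/MeOH/H2O, 50 °C; then dilute HCl to pH 3–4, 0 °C
Reagents that add atoms: potassium hydroxide, [K+].[OH-]
Why: One saponification cleaves both the methyl benzoate and the aryl pivalate; base cannot move the isolated alkenes, and the mild acidification avoids acid-induced cyclisation of the ortho-allyl phenol to a chroman.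

Compound list
1 | (R)-α-ionone; (3E)-4-[(1R)-2,6,6-trimethylcyclohex-2-en-1-yl]but-3-en-2-one | CC1=CCCC(C)(C)[C@H]1/C=C/C(C)=O | starting material
2 | (R)-dihydro-α-ionone; 4-[(1R)-2,6,6-trimethylcyclohex-2-en-1-yl]butan-2-one | CC1=CCCC(C)(C)[C@H]1CCC(C)=O | intermediate
3 | 2-methyl-2-{2-[(1R)-2,6,6-trimethylcyclohex-2-en-1-yl]ethyl}-1,3-dioxolane | CC1=CCCC(C)(C)[C@H]1CCC2(C)OCCO2 | intermediate
4 | (4R)-3,5,5-trimethyl-4-[2-(2-methyl-1,3-dioxolan-2-yl)ethyl]cyclohex-2-en-1-one (ring A enone; precursor of the key step) | CC1=CC(=O)CC(C)(C)[C@H]1CCC2(C)OCCO2 | intermediate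
5 | allene (propadiene) | C=C=C | starting material
6 | (1S,5R,6S)-4,4,6-trimethyl-8-methylidene-5-[2-(2-methyl-1,3-dioxolan-2-yl)ethyl]bicyclo[4.2.0]octan-2-one (cis-fused head-to-head photoadduct; C9 trans to C6) | C=C1C[C@]2(C)[C@H]1C(=O)CC(C)(C)[C@H]2CCC3(C)OCCO3 | intermediate
7 | (1R,5R,6S)-4,4,6-trimethyl-5-[2-(2-methyl-1,3-dioxolan-2-yl)ethyl]bicyclo[4.2.0]octane-2,8-dione (ring configuration of 6; not isolated) | O=C1C[C@]2(C)[C@H]1C(=O)CC(C)(C)[C@H]2CCC3(C)OCCO3 | intermediate
8 | 2-{(1S,2R)-1,3,3-trimethyl-2-[2-(2-methyl-1,3-dioxolan-2-yl)ethyl]-5-oxocyclohexyl}acetic acid | OC(=O)C[C@]1(C)CC(=O)CC(C)(C)[C@H]1CCC2(C)OCCO2 | intermediate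
9 | 2-{(1S,2R)-5-hydrazinylidene-1,3,3-trimethyl-2-[2-(2-methyl-1,3-dioxolan-2-yl)ethyl]cyclohexyl}acetic acid (potassium salt in the flask; not isolated) | OC(=O)C[C@]1(C)CC(=NN)CC(C)(C)[C@H]1CCC2(C)OCCO2 | intermediate
10 | 2-{(1S,2R)-1,3,3-trimethyl-2-[2-(2-methyl-1,3-dioxolan-2-yl)ethyl]cyclohexyl}acetic acid | OC(=O)C[C@]1(C)CCCC(C)(C)[C@H]1CCC2(C)OCCO2 | intermediate
11 | 2-{(1S,2R)-1,3,3-trimethyl-2-[2-(2-methyl-1,3-dioxolan-2-yl)ethyl]cyclohexyl}ethan-1-ol | OCC[C@]1(C)CCCC(C)(C)[C@H]1CCC2(C)OCCO2 | intermediate
12 | 2-{(1S,2R)-1,3,3-trimethyl-2-[2-(2-methyl-1,3-dioxolan-2-yl)ethyl]cyclohexyl}acetaldehyde | O=CC[C@]1(C)CCCC(C)(C)[C@H]1CCC2(C)OCCO2 | intermediate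
13 | 2-[(1S,2R)-1,3,3-trimethyl-2-(3-oxobutyl)cyclohexyl]acetaldehyde (not isolated) | O=CC[C@]1(C)CCCC(C)(C)[C@H]1CCC(C)=O | intermediate
14 | (4aR,8aR)-2,5,5,8a-tetramethyl-3,4,4a,5,6,7,8,8a-octahydronaphthalene-1-carbaldehyde (ent-drim-8-en-11-al) | CC1=C(C=O)[C@]2(C)CCCC(C)(C)[C@H]2CC1 | intermediate
15 | [(4aR,8aR)-2,5,5,8a-tetramethyl-3,4,4a,5,6,7,8,8a-octahydronaphthalen-1-yl]methanol (ent-drim-8-en-11-ol) | CC1=C(CO)[C@]2(C)CCCC(C)(C)[C@H]2CC1 | intermediate
16 | (4aR,8aR)-1-(bromomethyl)-2,5,5,8a-tetramethyl-3,4,4a,5,6,7,8,8a-octahydronaphthalene | CC1=C(CBr)[C@]2(C)CCCC(C)(C)[C@H]2CC1 | intermediate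
17 | (4aR,8aR)-1-(but-3-yn-1-yl)-2,5,5,8a-tetramethyl-3,4,4a,5,6,7,8,8a-octahydronaphthalene | CC1=C(CCC#C)[C@]2(C)CCCC(C)(C)[C@H]2CC1 | intermediate
18 | methyl 4-hydroxy-3-methylbenzoate | Cc1cc(C(=O)OC)ccc1O | starting material
19 | methyl 4-[(2,2-dimethylpropanoyl)oxy]-3-methylbenzoate | Cc1cc(C(=O)OC)ccc1OC(=O)C(C)(C)C | intermediate
20 | methyl 3-(bromomethyl)-4-[(2,2-dimethylpropanoyl)oxy]benzoate | BrCc1cc(C(=O)OC)ccc1OC(=O)C(C)(C)C | intermediate
21 | dimethyl{(1E)-2-methyl-4-[(4aR,8aR)-2,5,5,8a-tetramethyl-3,4,4a,5,6,7,8,8a-octahydronaphthalen-1-yl]but-1-en-1-yl}alumane (not isolated) | CC1=C(CC/C(C)=C/[Al](C)C)[C@]2(C)CCCC(C)(C)[C@H]2CC1 | intermediate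
22 | methyl 4-[(2,2-dimethylpropanoyl)oxy]-3-{(2E)-3-methyl-5-[(4aR,8aR)-2,5,5,8a-tetramethyl-3,4,4a,5,6,7,8,8a-octahydronaphthalen-1-yl]pent-2-en-1-yl}benzoate | CC1=C(CC/C(C)=C/Cc2cc(C(=O)OC)ccc2OC(=O)C(C)(C)C)[C@]3(C)CCCC(C)(C)[C@H]3CC1 | intermediate
23 | 4-hydroxy-3-{(2E)-3-methyl-5-[(4aR,8aR)-2,5,5,8a-tetramethyl-3,4,4a,5,6,7,8,8a-octahydronaphthalen-1-yl]pent-2-en-1-yl}benzoic acid | CC1=C(CC/C(C)=C/Cc2cc(C(=O)O)ccc2O)[C@]2(C)CCCC(C)(C)[C@H]2CC1 | target

Total step count: 16. Longest linear sequence: 14 steps (steps 1–12, 15 and 16, from (R)-α-ionone); the arene fragment takes 2 steps (13 and 14).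

Steps most likely to fail

Step 4. Bond formation at C10 may occur on the face syn to the C5 chain, allene may add head-to-tail, or the excited enone may dimerise or abstract hydrogen from its own side chain before it meets allene.

Step 9. The aldolisation may run in the other sense, with the enol or enamine of the methyl ketone (C7) attacking the aldehyde carbon C11 and closing an acetylcyclohexene instead of ring B. The fallback makes C9 the only possible nucleophile; it sets out from aldehyde 12 and returns at enal 14. Silylation (TMSCl, Et3N, DMF, 80 °C) gives the trimethylsilyl enol ether of the aldehyde F1. TiCl4 in CH2Cl2 at −78 °C then opens the dioxolane to an oxocarbenium ion at C8, which the enol ether captures intramolecularly (Mukaiyama aldol-type addition to a ketal) to give the β-(2-hydroxyethoxy) aldehyde F2. DBU in CH2Cl2 eliminates the alkoxy group to give 14.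

Step 15. Methyl instead of alkenyl may be transferred from aluminium in the palladium step, the organoaluminium species may attack the two ester groups, or the cross-coupling may stall. The fallback separates the two events; it sets out from alkyne 17 and bromide 20 and returns at 22. The alkenylalane 21 is quenched with I2 (THF, −30 °C) to the (E)-alkenyl iodide F3. Bromide 20 is converted with zinc dust and LiCl in THF into the benzylic zinc bromide F4, which tolerates both esters. Negishi coupling of F3 with F4 (Pd(PPh3)4, THF, rt) gives 22.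

Further compounds
F1 | step 9 | trimethyl[(2-{(1R,2R)-1,3,3-trimethyl-2-[2-(2-methyl-1,3-dioxolan-2-yl)ethyl]cyclohexyl}ethenyl)oxy]silane (E/Z mixture) | C[Si](C)(C)OC=C[C@]1(C)CCCC(C)(C)[C@H]1CCC2(C)OCCO2
F2 | step 9 | (4aR,8aR)-2-(2-hydroxyethoxy)-2,5,5,8a-tetramethyldecahydronaphthalene-1-carbaldehyde (mixture at C8 and C9) | O=CC1[C@]2(C)CCCC(C)(C)[C@H]2CCC1(C)OCCO
F3 | step 15 | (4aR,8aR)-1-[(3E)-4-iodo-3-methylbut-3-en-1-yl]-2,5,5,8a-tetramethyl-3,4,4a,5,6,7,8,8a-octahydronaphthalene | CC1=C(CC/C(C)=C/I)[C@]2(C)CCCC(C)(C)[C@H]2CC1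
F4 | step 15 | {5-(methoxycarbonyl)-2-[(2,2-dimethylpropanoyl)oxy]benzyl}zinc bromide | COC(=O)c1ccc(OC(=O)C(C)(C)C)c(C[Zn]Br)c1
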